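**Retrosynthetic overview**
1. Chebulic acid 19 comes from the protected isochromanone 17 by ether cleavage and acid hydrolysis.
2. The δ-lactone of 17 comes from the 3-substituted phthalide 11 by a one-carbon ring expansion: a glycolate carbon is inserted into the benzylic C–O bond, which makes C3–C4 and O2–C3 and sets C4 (C3 is set by equilibration).
3. 11 comes from an Evans alkylation of succinyl imide 10 with 3-bromophthalide 7, which sets the succinyl stereocentre.
4. 7 comes from phthalide 6, made by a [3+3] benzannulation of the aminomethylene derivative of tetronic acid with 1,3-dimethoxyacetone.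
5. Ring order: γ-lactone (purchased), then the benzene ring annulated onto it, then expansion to the δ-lactone.

Assumption: in hot dilute mineral acid the free acid settles in the isochromanone lactone form drawn for chebulic acid (the form in which it is isolated), so the last step converges on the target.

**Step 1**
Reactants: 1 tetronic acid [furan-2,4(3H,5H)-dione]; 2 N,N-dimethylformamide dimethyl acetal
Product: 3 3-[(dimethylamino)methylidene]furan-2,4(3H,5H)-dione
Conditions: PhMe, 23 °C
Reagents that add atoms: none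
Why: Enaminone formation by condensation of the acidic C3 methylene of a cyclic 1,3-dicarbonyl with an amide acetal is fast and clean; no stereocentre.

**Step 2**
Reactants: 3 3-[(dimethylamino)methylidene]furan-2,4(3H,5H)-dione; 4 1,3-dimethoxypropan-2-one
Product: 6 4,5,6-trimethoxy-2-benzofuran-1(3H)-one, via phenolic phthalide 5 (not isolated)
Conditions: t-BuOK, THF, 0 → 60 °C; N2 purge; then MeI, DMF, 23 °C
Reagents that add atoms: iodomethane (CI)
Why: Formal [3+3] benzannulation, in which the enolate of 4 displaces dimethylamine at the enaminone carbon (addition–elimination), the second α-carbon closes on the C4 ketone (intramolecular aldol condensation) and the ring aromatises to a 2,6-dimethoxyphenoxide that is O-methylated in the same pot (Williamson); no stereocentre.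

**Step 3**
Reactants: 6 4,5,6-trimethoxy-2-benzofuran-1(3H)-one
Product: 7 3-bromo-4,5,6-trimethoxy-2-benzofuran-1(3H)-one (racemic)
Conditions: NBS (1.1 equiv), AIBN, PhCF3, 85 °C
Reagents that add atoms: N-bromosuccinimide (O=C1CCC(=O)N1Br)
Why: Wohl–Ziegler radical bromination takes the only benzylic, α-oxygenated C–H position (C3); the product is racemic and this centre is erased in step 7.

**Step 4**
Reactants: 8 succinic anhydride
Product: 10 methyl 4-[(4R)-4-benzyl-2-oxo-1,3-oxazolidin-3-yl]-4-oxobutanoate, via imide acid 9 (not isolated)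
Conditions: n-BuLi, THF, −78 °C; 8, → 0 °C; then MeI, DMF, 23 °C
Reagents that add atoms: (R)-4-benzyl-1,3-oxazolidin-2-one (O=C1N[C@H](Cc2ccccc2)CO1); iodomethane (CI)
Why: The lithiated oxazolidinone opens the anhydride (N-acylation) and the lithium carboxylate is then O-methylated; the only stereocentre is that of the auxiliary.

**Step 5**
Reactants: 10 methyl 4-[(4R)-4-benzyl-2-oxo-1,3-oxazolidin-3-yl]-4-oxobutanoate; 7 3-bromo-4,5,6-trimethoxy-2-benzofuran-1(3H)-one
Product: 11 methyl (3S)-4-[(4R)-4-benzyl-2-oxo-1,3-oxazolidin-3-yl]-4-oxo-3-(5,6,7-trimethoxy-3-oxo-1,3-dihydro-2-benzofuran-1-yl)butanoate (both epimers at the benzofuranyl carbon)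
Conditions: NaHMDS (1.0 equiv), THF, −78 °C; then 7, −78 → −40 °C
Reagents that add atoms: none
Why: Evans asymmetric alkylation, in which the chelated (Z)-sodium enolate is alkylated by the reactive α-bromo acylal on the face away from the benzyl group, giving the (S) succinyl centre; the benzofuranyl carbon forms as both epimers, which converge in step 7.

**Step 6**
Reactants: 12 methyl glycolate
Product: 14 1-methoxy-1,2-bis(trimethylsilyloxy)ethene, via methyl (trimethylsilyloxy)acetate 13 (not isolated)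
Conditions: TMSCl, Et3N, THF, 0 °C; then LDA, TMSCl, −78 → 23 °C
Reagents that add atoms: chlorotrimethylsilane (C[Si](C)(C)Cl)
Why: O-silylation, then kinetic enolisation and enolate O-silylation, is the standard preparation of a ketene silyl acetal (Mukaiyama donor); no stereocentre.

**Step 7**
Reactants: 11 methyl (3S)-4-[(4R)-4-benzyl-2-oxo-1,3-oxazolidin-3-yl]-4-oxo-3-(5,6,7-trimethoxy-3-oxo-1,3-dihydro-2-benzofuran-1-yl)butanoate; 14 1-methoxy-1,2-bis(trimethylsilyloxy)ethene
Product: 17 methyl (3S,4S)-4-[(2S)-1-[(4R)-4-benzyl-2-oxo-1,3-oxazolidin-3-yl]-4-methoxy-1,4-dioxobutan-2-yl]-5,6,7-trimethoxy-1-oxo-3,4-dihydro-1H-2-benzopyran-3-carboxylate, via ring-opened bis-silyl adduct 15 (not isolated), via acid chloride 16 (not isolated)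
Conditions: TMSOTf (20 mol %), CH2Cl2, −40 → 0 °C; then (COCl)2, DMF (cat.), 0 → 23 °C; evaporate; then DBU (20 mol %), CH2Cl2, 23 °C
Reagents that add atoms: none
Why: Proposed new method: a Lewis-acid ring expansion of a phthalide by formal insertion of a glycolate carbon into the benzylic C–O bond. TMSOTf silylates the lactone carbonyl and ionises the 2,4-dimethoxybenzylic C–O bond (either C3 epimer gives the same cation). The cation holds the succinyl C–H in the arene plane (A1,3 strain) and is captured by 14 on the face away from the acyl-oxazolidinone, which should set C4 as (S). The silyl ester is converted into the acid chloride and re-closes onto the new silyl ether, so the same carboxyl group now sits in a six-membered lactone without a free hydroxyl ever being available to the imide. DBU then equilibrates the acidic C3 centre to the trans (3S) lactone. The closest known reactions are Mukaiyama-type SN1 alkylations of α-chiral secondary benzylic acetates with silyl nucleophiles and the acidolysis of 2,4-dimethoxybenzyl esters.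

**Step 8**
Reactants: 17 methyl (3S,4S)-4-[(2S)-1-[(4R)-4-benzyl-2-oxo-1,3-oxazolidin-3-yl]-4-methoxy-1,4-dioxobutan-2-yl]-5,6,7-trimethoxy-1-oxo-3,4-dihydro-1H-2-benzopyran-3-carboxylate
Product: 19 chebulic acid, via triphenol imide 18 (not isolated)
Conditions: BBr3, CH2Cl2, −78 → 23 °C; then H2O, 3 M HCl, 90 °C (Ar)
Reagents that add atoms: water (O)
Why: BBr3 cleaves the three aryl methyl ethers (Lewis-acid ether cleavage) and hot aqueous acid then hydrolyses the two methyl esters and the N-acyl oxazolidinone without touching the three stereocentres, the free acid closing again to the isochromanone lactone.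

**Compound list**
1 | tetronic acid, furan-2,4(3H,5H)-dione | O=C1CC(=O)CO1 | starting material
2 | N,N-dimethylformamide dimethyl acetal | COC(OC)N(C)C | starting material
3 | 3-[(dimethylamino)methylidene]furan-2,4(3H,5H)-dione | CN(C)C=C1C(=O)COC1=O | intermediate
4 | 1,3-dimethoxypropan-2-one | COCC(=O)COC | starting material
5 | 5-hydroxy-4,6-dimethoxy-2-benzofuran-1(3H)-one | O=C1OCc2c1cc(OC)c(O)c2OC | intermediate
6 | 4,5,6-trimethoxy-2-benzofuran-1(3H)-one | O=C1OCc2c1cc(OC)c(OC)c2OC | intermediate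
7 | 3-bromo-4,5,6-trimethoxy-2-benzofuran-1(3H)-one (racemic) | O=C1OC(Br)c2c1cc(OC)c(OC)c2OC | intermediate
8 | succinic anhydride | O=C1CCC(=O)O1 | starting material
9 | 4-[(4R)-4-benzyl-2-oxo-1,3-oxazolidin-3-yl]-4-oxobutanoic acid (lithium salt in the flask) | OC(=O)CCC(=O)N1[C@H](Cc2ccccc2)COC1=O | intermediate
10 | methyl 4-[(4R)-4-benzyl-2-oxo-1,3-oxazolidin-3-yl]-4-oxobutanoate | COC(=O)CCC(=O)N1[C@H](Cc2ccccc2)COC1=O | intermediate
11 | methyl (3S)-4-[(4R)-4-benzyl-2-oxo-1,3-oxazolidin-3-yl]-4-oxo-3-(5,6,7-trimethoxy-3-oxo-1,3-dihydro-2-benzofuran-1-yl)butanoate (epimers at the benzofuranyl carbon) | COC(=O)C[C@@H](C1OC(=O)c2cc(OC)c(OC)c(OC)c12)C(=O)N3[C@H](Cc4ccccc4)COC3=O | intermediate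
12 | methyl glycolate | COC(=O)CO | starting material
13 | methyl 2-(trimethylsilyloxy)acetate | COC(=O)CO[Si](C)(C)C | intermediate
14 | 1-methoxy-1,2-bis(trimethylsilyloxy)ethene | COC(O[Si](C)(C)C)=CO[Si](C)(C)C | intermediate
15 | dimethyl (3S,4S)-4-{[(4R)-4-benzyl-2-oxo-1,3-oxazolidin-3-yl]carbonyl}-3-{2,3,4-trimethoxy-6-[(trimethylsilyloxy)carbonyl]phenyl}-2-(trimethylsilyloxy)hexanedioate (C2 epimers) | COC(=O)C[C@H](C(=O)N3[C@H](Cc4ccccc4)COC3=O)[C@@H](c1c(C(=O)O[Si](C)(C)C)cc(OC)c(OC)c1OC)C(O[Si](C)(C)C)C(=O)OC | intermediate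
16 | dimethyl (3S,4S)-4-{[(4R)-4-benzyl-2-oxo-1,3-oxazolidin-3-yl]carbonyl}-3-[6-(chlorocarbonyl)-2,3,4-trimethoxyphenyl]-2-(trimethylsilyloxy)hexanedioate (C2 epimers) | COC(=O)C[C@H](C(=O)N3[C@H](Cc4ccccc4)COC3=O)[C@@H](c1c(C(Cl)=O)cc(OC)c(OC)c1OC)C(O[Si](C)(C)C)C(=O)OC | intermediate
17 | methyl (3S,4S)-4-[(2S)-1-[(4R)-4-benzyl-2-oxo-1,3-oxazolidin-3-yl]-4-methoxy-1,4-dioxobutan-2-yl]-5,6,7-trimethoxy-1-oxo-3,4-dihydro-1H-2-benzopyran-3-carboxylate | COC(=O)C[C@H](C(=O)N3[C@H](Cc4ccccc4)COC3=O)[C@H]1c2c(cc(OC)c(OC)c2OC)C(=O)O[C@@H]1C(=O)OC | intermediate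
18 | methyl (3S,4S)-4-[(2S)-1-[(4R)-4-benzyl-2-oxo-1,3-oxazolidin-3-yl]-4-methoxy-1,4-dioxobutan-2-yl]-5,6,7-trihydroxy-1-oxo-3,4-dihydro-1H-2-benzopyran-3-carboxylate | COC(=O)C[C@H](C(=O)N3[C@H](Cc4ccccc4)COC3=O)[C@H]1c2c(cc(O)c(O)c2O)C(=O)O[C@@H]1C(=O)OC | intermediate
19 | chebulic acid, (2S)-2-[(3S,4S)-3-carboxy-5,6,7-trihydroxy-1-oxo-3,4-dihydro-1H-2-benzopyran-4-yl]butanedioic acid | O=C(O)C[C@H](C(=O)O)[C@H]1c2c(cc(O)c(O)c2O)C(=O)O[C@@H]1C(=O)O | target

**Step count and risks**
Total steps: 8. Longest linear sequence: 6 (steps 1, 2, 3, 5, 7, 8).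

Step 2 is at risk because the annulation is run on a lactone-bearing enaminone: the vinylogous tetronate may stall before the aldol closure, base may open the lactone, or closure may occur at the lactone carbonyl. The fallback builds the arene before the lactone; it sets out from 2 and 4 and comes back at 6. Methyl acetoacetate (commercial) is condensed with 2 to give methyl 2-[(dimethylamino)methylidene]-3-oxobutanoate F1, which is annulated with 4 (t-BuOK, THF) to methyl 4-hydroxy-3,5-dimethoxy-2-methylbenzoate F2. O-Methylation (MeI, K2CO3) gives methyl 3,4,5-trimethoxy-2-methylbenzoate F3, Wohl–Ziegler bromination (NBS, AIBN) gives methyl 2-(bromomethyl)-3,4,5-trimethoxybenzoate F4, and heating at 140 °C closes the lactone to 6.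

Step 3 is at risk because NBS may brominate the electron-rich ring at C7 instead of the benzylic position. The fallback avoids radical chemistry; it sets out from 6 and comes back at 11. Deprotonation of 6 (LiHMDS, −78 °C) and oxidation of the C3 anion with the Davis oxaziridine gives 3-hydroxy-4,5,6-trimethoxy-2-benzofuran-1(3H)-one F5, and acetylation (Ac2O, pyridine) gives 5,6,7-trimethoxy-3-oxo-1,3-dihydro-2-benzofuran-1-yl acetate F6. The chlorotitanium enolate of 10 (TiCl4, i-Pr2NEt, CH2Cl2, −78 °C) then alkylates the acyl-oxocarbenium ion released from F6 with the same facial sense as in step 5, giving 11.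

Step 7, the proposed ring expansion, is the least certain: the benzylic cation may lose a proton to the benzylidene succinate, the nucleophile may take the wrong face at C4, or an ester carbonyl may intercept the cation. The fallback uses only established reaction types; it sets out from 6 and comes back at 19. Claisen acylation of the C3 anion of 6 (LiHMDS, dimethyl oxalate) gives methyl 2-oxo-2-(5,6,7-trimethoxy-3-oxo-1,3-dihydro-2-benzofuran-1-yl)acetate F7. SmI2 cleaves its α-acyloxy C–O bond and acid closes the enol lactone to methyl 5,6,7-trimethoxy-1-oxo-1H-2-benzopyran-3-carboxylate F8. NaOMe opens F8 to the arylpyruvate enolate, which adds to maleimide under a cinchona squaramide catalyst to give methyl 2-[1-[(3S)-2,5-dioxopyrrolidin-3-yl]-3-methoxy-2,3-dioxopropyl]-3,4,5-trimethoxybenzoate F9. Noyori-type transfer hydrogenation (Ru–TsDPEN, HCO2H/Et3N) with dynamic kinetic resolution of the ketone-flanked benzylic centre, followed by lactonisation, gives methyl (3S,4S)-4-[(3S)-2,5-dioxopyrrolidin-3-yl]-5,6,7-trimethoxy-1-oxo-3,4-dihydro-1H-2-benzopyran-3-carboxylate F10. BBr3 and then hot aqueous HCl give 19.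

Further compounds
F1 | step 2 | methyl 2-[(dimethylamino)methylidene]-3-oxobutanoate | CC(=O)C(=CN(C)C)C(=O)OC
F2 | step 2 | methyl 4-hydroxy-3,5-dimethoxy-2-methylbenzoate | COC(=O)c1cc(OC)c(O)c(OC)c1C
F3 | step 2 | methyl 3,4,5-trimethoxy-2-methylbenzoate | COC(=O)c1cc(OC)c(OC)c(OC)c1C
F4 | step 2 | methyl 2-(bromomethyl)-3,4,5-trimethoxybenzoate | COC(=O)c1cc(OC)c(OC)c(OC)c1CBr
F5 | step 3 | 3-hydroxy-4,5,6-trimethoxy-2-benzofuran-1(3H)-one | O=C1OC(O)c2c1cc(OC)c(OC)c2OC
F6 | step 3 | 5,6,7-trimethoxy-3-oxo-1,3-dihydro-2-benzofuran-1-yl acetate | CC(=O)OC1OC(=O)c2cc(OC)c(OC)c(OC)c12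
F7 | step 7 | methyl 2-oxo-2-(5,6,7-trimethoxy-3-oxo-1,3-dihydro-2-benzofuran-1-yl)acetate | COC(=O)C(=O)C1OC(=O)c2cc(OC)c(OC)c(OC)c12
F8 | step 7 | methyl 5,6,7-trimethoxy-1-oxo-1H-2-benzopyran-3-carboxylate | COC(=O)C1=Cc2c(cc(OC)c(OC)c2OC)C(=O)O1
F9 | step 7 | methyl 2-[1-[(3S)-2,5-dioxopyrrolidin-3-yl]-3-methoxy-2,3-dioxopropyl]-3,4,5-trimethoxybenzoate | COC(=O)C(=O)C([C@@H]1CC(=O)NC1=O)c1c(C(=O)OC)cc(OC)c(OC)c1OC
F10 | step 7 | methyl (3S,4S)-4-[(3S)-2,5-dioxopyrrolidin-3-yl]-5,6,7-trimethoxy-1-oxo-3,4-dihydro-1H-2-benzopyran-3-carboxylate | O=C1C[C@H](C(=O)N1)[C@H]3c2c(cc(OC)c(OC)c2OC)C(=O)O[C@@H]3C(=O)OC
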